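## Retrosynthetic overview

- The target is a cis-fused hexahydronaphthalene: ring A = cyclohexene C1–C2=C3–C4–C4a–C8a with all four stereocentres, ring B = C4a–C5(=O)–C6(CO2Me)=C7(C16H33)–C8H2–C8a.
- Feature that makes the key step possible: ring B is a cyclic vinylogous β-keto ester, so its C6=C7 bond joins a 1,3-dicarbonyl carbon (C6) to a carbon (C7) that can be a ketone standing 1,5 to C5 (path C5, C4a, C8a, C8, C7). Ring B is therefore closed last, through C6=C7, by an intramolecular Knoevenagel condensation.
- The β-keto ester (on C4a) and the cis 2-oxoalkyl chain (on C8a) are unfolded from a temporary δ-lactone fused at C4a–C8a. Claisen opening with methyl acetate brings in C6; the lactone carbinol carbon, the only stereocentre carried into the synthesis, is oxidised to the C7 ketone in the key step and so erased.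
- Ring A is made before that by an endo Diels–Alder reaction of a 2-pyrone (a ring-locked Z,E-muconate half ester, temporary ring) with the (R)-δ-lactone; SmI2 then cuts the O–C(=O) bridge to the trans-1,4-diester with kinetic protonation at C4.
- Order of ring formation: δ-lactone (ring-closing metathesis) and 2-pyrone (both temporary), then ring A (Diels–Alder, lactone-bridged), then ring B last (Knoevenagel).

Key step: step 10

Assumption: heptadecanal, octadecan-2-one and (−)-B-allyldiisopinocampheylborane are taken as commercial; the β-methyl enoate of step 4 is used as its E/Z mixture because its geometry is lost in the dienolate of step 5; hexadecyl means n-C16H33.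

## Route

Step 1
Reactants: 1 heptadecanal
Product: 3 (R)-icos-1-en-4-ol, via diisopinocampheylborinate ester 2 (not isolated)
Conditions: (−)-Ipc2B(allyl) (from (+)-α-pinene), Et2O, −78 °C; then NaOH, H2O2, 0 °C to rt
Reagents that add atoms: (−)-B-allyldiisopinocampheylborane, C=CCB([C@@H]1C[C@@H]2C[C@H]([C@H]1C)C2(C)C)[C@@H]1C[C@@H]2C[C@H]([C@H]1C)C2(C)C
Why: Asymmetric allylboration through a chair-like six-membered transition state; this antipode of the reagent should deliver allyl to the Si face of the unbranched aldehyde and so set the (R) carbinol centre.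

Step 2
Reactants: 3 (R)-icos-1-en-4-ol
Product: 4 (R)-icos-1-en-4-yl prop-2-enoate
Conditions: acryloyl chloride, Et3N, DMAP (cat.), CH2Cl2, 0 °C
Reagents that add atoms: acryloyl chloride, C=CC(=O)Cl
Why: O-Acylation of a secondary alcohol with an acid chloride; the stereocentre is not touched.

Step 3
Reactants: 4 (R)-icos-1-en-4-yl prop-2-enoate
Product: 5 (R)-6-hexadecyl-5,6-dihydro-2H-pyran-2-one
Conditions: second-generation Grubbs catalyst RuCl2(=CHPh)(PCy3)(H2IMes) (5 mol %), CH2Cl2, 40 °C
Reagents that add atoms: none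
Why: Ring-closing metathesis of the acrylate and terminal alkene to the six-membered α,β-unsaturated δ-lactone, driven by loss of ethylene.

Step 4
Reactants: 6 octadecan-2-one
Product: 7 methyl 3-methylnonadec-2-enoate (E/Z mixture)
Conditions: (MeO)2P(O)CH2CO2Me, NaH, THF, 65 °C
Reagents that add atoms: trimethyl phosphonoacetate, COC(=O)CP(=O)(OC)OC
Why: Horner–Wadsworth–Emmons olefination of a methyl ketone; the double-bond geometry is irrelevant for the next step.

Step 5
Reactants: 7 methyl 3-methylnonadec-2-enoate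
Product: 9 methyl 4-hexadecyl-2-oxo-2H-pyran-6-carboxylate, via potassium dienolate 8 (not isolated)
Conditions: (CO2Me)2, KOMe, Et2O–MeOH, 0 °C to rt; then HCl, AcOH, 80 °C
Reagents that add atoms: dimethyl oxalate, COC(=O)C(=O)OC
Why: Vinylogous Claisen condensation of the potassium dienolate with dimethyl oxalate, expected at the less hindered γ-methyl group, followed by acid-mediated enol lactonisation with loss of methanol; this is the classical oxalate route to 4-alkyl-2-pyrone-6-carboxylates.

Step 6
Reactants: 9 methyl 4-hexadecyl-2-oxo-2H-pyran-6-carboxylate; 5 (R)-6-hexadecyl-5,6-dihydro-2H-pyran-2-one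
Product: 10 endo-anti cycloadduct (8-hexadecyl-1-methoxycarbonyl-2-oxabicyclo[2.2.2]oct-7-en-3-one cis-fused at C5–C6 to the (R)-δ-lactone)
Conditions: CH2Cl2, 13 kbar, 45 °C
Reagents that add atoms: none
Why: Diels–Alder reaction of a 2-pyrone with an α,β-unsaturated lactone under high pressure (negative activation volume, no CO2 extrusion): the nucleophilic pyrone C3, reinforced by the 4-hexadecyl group, should bond to the lactone β-carbon and C6 to the α-carbon, the endo transition state places the lactone ring anti to the O–C(=O) bridge, and attack anti to the hexadecyl group of 5 transfers its (R) centre to the three new CH stereocentres and the C–O bridgehead.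

Step 7
Reactants: 10 endo-anti cycloadduct
Product: 11 (3R,4aR,5S,8R,8aS)-3,6-dihexadecyl-8-(methoxycarbonyl)-1-oxo-3,4,4a,5,8,8a-hexahydro-1H-isochromene-5-carboxylic acid
Conditions: SmI2, HMPA, t-BuOH, THF, −78 °C; aq. HCl work-up
Reagents that add atoms: none
Why: Samarium diiodide reduction of an α-acyloxy ester (electron transfer, β-scission of the allylic bridgehead C–O bond, second electron transfer) should give the carboxylate and a samarium ester dienolate, whose kinetic α-protonation from the face opposite the neighbouring lactone carbonyl sets C8 (ester cis to the ring-fusion acyl group) and keeps the ring alkene out of conjugation; the δ-lactone and the methyl ester are inert under these conditions.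

Step 8
Reactants: 11 the carboxylic acid
Product: 12 dimethyl (3R,4aR,5S,8R,8aS)-3,6-dihexadecyl-1-oxo-3,4,4a,5,8,8a-hexahydro-1H-isochromene-5,8-dicarboxylate
Conditions: Me3SiCHN2, PhMe–MeOH, 0 °C
Reagents that add atoms: trimethylsilyldiazomethane, C[Si](C)(C)C=[N+]=[N-]
Why: Base-free methyl esterification of a carboxylic acid with a diazoalkane, so that no epimerisable centre meets base.

Step 9
Reactants: 12 the lactone diester
Product: 13 dimethyl (1S,4R,5S,6R)-2-hexadecyl-6-[(2R)-2-hydroxyoctadecyl]-5-(3-methoxy-3-oxopropanoyl)cyclohex-2-ene-1,4-dicarboxylate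
Conditions: MeOAc, LiN(SiMe3)2, THF, −78 °C; then 12, −78 °C; AcOH quench at −78 °C
Reagents that add atoms: methyl acetate, CC(=O)OC
Why: Claisen-type acylation of an ester enolate by the lactone, which is far more electrophilic than the two α-branched methyl esters; the tetrahedral lithium hemiketal prevents double addition, and the cold acidic quench should avoid enolisation of the allylic ester stereocentres (13 is in equilibrium with its cyclic hemiketal).

Step 10
Reactants: 13 the δ-hydroxy β-keto ester
Product: 15 trimethyl (1S,4R,4aS,8aR)-2,7-dihexadecyl-5-oxo-1,4,4a,5,8,8a-hexahydronaphthalene-1,4,6-tricarboxylate, via diketo ester 14 (not isolated)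
Conditions: Dess–Martin periodinane (1.1 equiv), CH2Cl2, 0 °C to rt; then piperidine (0.3 equiv), 4 Å MS, 40 °C
Reagents that add atoms: none
Why: Dess–Martin oxidation converts the secondary carbinol, the stereocentre that relayed the absolute configuration, into the C7 ketone and gives 1,5-dicarbonyl compound 14, in which the doubly activated C6 methylene and the C7 ketone sit on cis substituents of C4a and C8a; piperidine and the acetic acid set free by the periodinane then form piperidinium acetate, which promotes an intramolecular Knoevenagel condensation (enol or enamine addition of C6 to the C7 carbonyl, then E1cB loss of water) to the tetrasubstituted C6=C7 alkene. The closest known reaction type is the aldol-condensation half of a Robinson annulation with a β-keto ester component. Ring B is closed by a 6-(enolendo)-exo-trig attack. No stereocentre is created, the carbinol centre is deliberately destroyed, and the four ring-A centres are not touched. The step needs condensation through C6 instead of the ketone α-carbons, which the acidity of the β-keto ester secures, and retention of the cis ring fusion (C4a is α to the ketone) and of the two β,γ-unsaturated esters, which the near-neutral amine–acetate medium and the fast cis-1,2 ring closure should secure.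

## Compound list

1 | heptadecanal | CCCCCCCCCCCCCCCCC=O | starting material
2 | (R)-icos-1-en-4-yl diisopinocampheylborinate | C=CC[C@H](OB([C@@H]1C[C@@H]2C[C@H]([C@H]1C)C2(C)C)[C@@H]1C[C@@H]2C[C@H]([C@H]1C)C2(C)C)CCCCCCCCCCCCCCCC | intermediate
3 | (R)-icos-1-en-4-ol | C=CC[C@H](O)CCCCCCCCCCCCCCCC | intermediate
4 | (R)-icos-1-en-4-yl prop-2-enoate | C=CC[C@H](OC(=O)C=C)CCCCCCCCCCCCCCCC | intermediate
5 | (R)-6-hexadecyl-5,6-dihydro-2H-pyran-2-one | O=C1C=CC[C@@H](CCCCCCCCCCCCCCCC)O1 | intermediate
6 | octadecan-2-one | CC(=O)CCCCCCCCCCCCCCCC | starting material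
7 | methyl 3-methylnonadec-2-enoate (E/Z mixture, E isomer drawn) | COC(=O)/C=C(\C)CCCCCCCCCCCCCCCC | intermediate
8 | potassium 4-hexadecyl-1,6-dimethoxy-1,6-dioxohexa-2,4-dien-2-olate (E/Z mixture) | [K+].[O-]C(=CC(CCCCCCCCCCCCCCCC)=CC(=O)OC)C(=O)OC | intermediate
9 | methyl 4-hexadecyl-2-oxo-2H-pyran-6-carboxylate | COC(=O)C1=CC(CCCCCCCCCCCCCCCC)=CC(=O)O1 | intermediate
10 | endo-anti cycloadduct: methyl 8-hexadecyl-3-oxo-2-oxabicyclo[2.2.2]oct-7-ene-1-carboxylate cis-fused at C5/C6 to the δ-lactone (lactone C=O on C6, lactone CH2 on C5, lactone ring anti to the O2–C3 bridge, (R)-carbinol hexadecyl pointing away from the bicycle) | CCCCCCCCCCCCCCCCC1=C[C@@]3(C(=O)OC)[C@H]2C(=O)O[C@H](CCCCCCCCCCCCCCCC)C[C@H]2[C@@H]1C(=O)O3 | intermediate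
11 | (3R,4aR,5S,8R,8aS)-3,6-dihexadecyl-8-(methoxycarbonyl)-1-oxo-3,4,4a,5,8,8a-hexahydro-1H-isochromene-5-carboxylic acid | CCCCCCCCCCCCCCCCC1=C[C@@H](C(=O)OC)[C@H]2C(=O)O[C@H](CCCCCCCCCCCCCCCC)C[C@H]2[C@@H]1C(=O)O | intermediate
12 | dimethyl (3R,4aR,5S,8R,8aS)-3,6-dihexadecyl-1-oxo-3,4,4a,5,8,8a-hexahydro-1H-isochromene-5,8-dicarboxylate | CCCCCCCCCCCCCCCCC1=C[C@@H](C(=O)OC)[C@H]2C(=O)O[C@H](CCCCCCCCCCCCCCCC)C[C@H]2[C@@H]1C(=O)OC | intermediate
13 | dimethyl (1S,4R,5S,6R)-2-hexadecyl-6-[(2R)-2-hydroxyoctadecyl]-5-(3-methoxy-3-oxopropanoyl)cyclohex-2-ene-1,4-dicarboxylate | CCCCCCCCCCCCCCCCC1=C[C@@H](C(=O)OC)[C@@H](C(=O)CC(=O)OC)[C@@H](C[C@H](O)CCCCCCCCCCCCCCCC)[C@@H]1C(=O)OC | intermediate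
14 | dimethyl (1S,4R,5S,6R)-2-hexadecyl-5-(3-methoxy-3-oxopropanoyl)-6-(2-oxooctadecyl)cyclohex-2-ene-1,4-dicarboxylate | CCCCCCCCCCCCCCCCC1=C[C@@H](C(=O)OC)[C@@H](C(=O)CC(=O)OC)[C@@H](CC(=O)CCCCCCCCCCCCCCCC)[C@@H]1C(=O)OC | intermediate
15 | trimethyl (1S,4R,4aS,8aR)-2,7-dihexadecyl-5-oxo-1,4,4a,5,8,8a-hexahydronaphthalene-1,4,6-tricarboxylate | CCCCCCCCCCCCCCCCC1=C[C@@H](C(=O)OC)[C@H]2C(=O)C(C(=O)OC)=C(CCCCCCCCCCCCCCCC)C[C@H]2[C@@H]1C(=O)OC | target

## Step count and risks

Total step count: 10. Longest linear sequence: 8 steps (1, 2, 3, 6, 7, 8, 9, 10).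

Steps most likely to fail:

Step 6. The cycloaddition of two electron-poor partners may be too slow even under pressure, or may lose regio- or facial control. The fallback sets out from 5 and comes back at 10. Bromine addition (Br2, CH2Cl2, 0 °C) gives the trans-dibromide (6R)-3,4-dibromo-6-hexadecyloxan-2-one F1, and Et3N then eliminates HBr to (6R)-3-bromo-6-hexadecyl-5,6-dihydro-2H-pyran-2-one F2. This is a 2-halo-enoate with a lower-lying LUMO, a known way to raise dienophile reactivity. Its cycloaddition with 9 gives the 6-bromo cycloadduct F3. Radical debromination (Bu3SnH, AIBN, PhH, 80 °C), with hydrogen delivery to the α-lactone radical from the open exo face, returns to 10.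

Step 7. The electron-transfer cleavage may over-reduce, or the samarium dienolate may be protonated from the wrong face or at the γ-carbon, giving the C8 epimer or the conjugated ester. The fallback sets out from 10 and comes back at 12, so steps 7 and 8 are bypassed. Mild methanolysis (K2CO3 cat., MeOH, 0 °C) of the strained, activated bridging lactone gives dimethyl (3R,4aS,5S,8S,8aS)-3,6-dihexadecyl-8-hydroxy-1-oxo-3,4,4a,5,8,8a-hexahydro-1H-isochromene-5,8-dicarboxylate F4. Acylation with methyl chlorooxoacetate (pyridine, DMAP, CH2Cl2) gives the tertiary methyl oxalate F5. Tin hydride deoxygenation of this oxalate (Bu3SnH, AIBN, PhMe, 110 °C) generates the allylic, ester-stabilised C8 radical, which should take hydrogen on the face opposite the lactone carbonyl and give 12.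

Step 9. The basic enolate may deprotonate the allylic ester α-hydrogens, with epimerisation at C5 or C8, or attack a methyl ester. The fallback sets out from 12 and comes back at 13. Reduction with i-Bu2AlH (1.05 equiv, CH2Cl2, −78 °C) takes the lactone to dimethyl (3R,4aR,5S,8R,8aS)-3,6-dihexadecyl-1-hydroxy-3,4,4a,5,8,8a-hexahydro-1H-isochromene-5,8-dicarboxylate F6 (anomer mixture). Roskamp homologation of its open hydroxy-aldehyde form (methyl diazoacetate, SnCl2 cat., CH2Cl2, rt) gives β-keto ester 13 without any base.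

Further compounds
F1 | step 6 | (6R)-3,4-dibromo-6-hexadecyloxan-2-one (trans-dibromide, diastereomer mixture at C3/C4) | O=C1C(Br)C(Br)C[C@@H](CCCCCCCCCCCCCCCC)O1
F2 | step 6 | (6R)-3-bromo-6-hexadecyl-5,6-dihydro-2H-pyran-2-one | O=C1C(Br)=CC[C@@H](CCCCCCCCCCCCCCCC)O1
F3 | step 6 | 6-bromo analogue of cycloadduct 10 (bromine on the bicyclooctene carbon that carries the δ-lactone carbonyl) | CCCCCCCCCCCCCCCCC1=C[C@@]3(C(=O)OC)[C@@]2(Br)C(=O)O[C@H](CCCCCCCCCCCCCCCC)C[C@H]2[C@@H]1C(=O)O3
F4 | step 7 | dimethyl (3R,4aS,5S,8S,8aS)-3,6-dihexadecyl-8-hydroxy-1-oxo-3,4,4a,5,8,8a-hexahydro-1H-isochromene-5,8-dicarboxylate | CCCCCCCCCCCCCCCCC1=C[C@@](O)(C(=O)OC)[C@H]2C(=O)O[C@H](CCCCCCCCCCCCCCCC)C[C@H]2[C@@H]1C(=O)OC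
F5 | step 7 | dimethyl (3R,4aS,5S,8S,8aS)-3,6-dihexadecyl-8-[(2-methoxy-2-oxoacetyl)oxy]-1-oxo-3,4,4a,5,8,8a-hexahydro-1H-isochromene-5,8-dicarboxylate | CCCCCCCCCCCCCCCCC1=C[C@@](OC(=O)C(=O)OC)(C(=O)OC)[C@H]2C(=O)O[C@H](CCCCCCCCCCCCCCCC)C[C@H]2[C@@H]1C(=O)OC
F6 | step 9 | dimethyl (3R,4aR,5S,8R,8aS)-3,6-dihexadecyl-1-hydroxy-3,4,4a,5,8,8a-hexahydro-1H-isochromene-5,8-dicarboxylate (anomer mixture at C1) | CCCCCCCCCCCCCCCCC1=C[C@@H](C(=O)OC)[C@H]2C(O)O[C@H](CCCCCCCCCCCCCCCC)C[C@H]2[C@@H]1C(=O)OC
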